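common to all: left-handed substrate 0.0010 M; right-handed substrate 0.0010 M; gas 0.034 mM (held)
- Thursday's: precatalyst 0.2 mol%; run made earlier
- Monday's: precatalyst 0.31 mol%; run made earlier
- flask: precatalyst 0.14 mol%; time 4.0 min

| run | time / min | right-handed substrate / % | left-handed substrate / % | left-handed product / % |
|---|---|---|---|---|
| Thursday's | 0.333 | 46 | 17 | 37 |
| Thursday's | 0.833 | 31 | 0 | 65 |
| Thursday's | 1.50 | 16 | 2 | 74 |
| Thursday's | 2.50 | 3 | 2 | 78 |
| Monday's | 0.667 | 33 | 1 | 63 |
| Monday's | 1.33 | 13 | 0 | 72 |
| Monday's | 2.00 | 8 | 0 | 75 |
| Monday's | 2.50 | 0 | 0 | 76 |

(readings scatter by 1.5 percentage points)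

- free catalyst is single-handed; left-handed substrate and right-handed substrate are mirror images of each other, charged as a racemate, each of them at the stated concentration
- at the start none of reagent is dissolved
- what may be going on: reagent + catalyst intermediate B -> free catalyst + right-handed product; left-handed substrate <-> right-handed substrate; precatalyst -> free catalyst; free catalyst + right-handed substrate <-> catalyst intermediate B; free catalyst + left-handed substrate <-> catalyst intermediate A; reagent + catalyst intermediate A -> free catalyst + left-handed product; gas <-> reagent

- whether the excess of right-handed substrate over left-handed substrate among what is left of the two reaches 90% by 4.0 min (no / yes)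
- the highest excess of right-handed substrate over left-handed substrate among what is left of the two up to 4.0 min

**Removing time.** By 4.0 min the flask must show the wanted excess at least once, so [left-handed substrate]/[right-handed substrate] has to fall to 0.0526. Divide the two fractional loss rates and time drops out; the loading goes too, if both losses carry the same catalyst. Thursday's first reading gives 12.9 for the selectivity factor, the logarithm of the fraction of left-handed substrate remaining over that of the fraction of right-handed substrate remaining.

**First doubt.** One reading is thin. But on Monday's run, at another loading, s turns right-handed substrate at 33% into left-handed substrate at 0.231%, and you read 1%, with scatter 1.5 percentage points. So s stands, and in this flask it places the crossing with right-handed substrate at 39.1% of both charged.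

**Second doubt.** The rule has no floor, yet racemisation can refeed left-handed substrate, and loading would not speed that step. Thursday's and Monday's readings with plenty of right-handed substrate pool to a ratio of 0.0323, a loose reading. Scaled fully to this flask's 0.14 mol%, it becomes 0.0588, an excess of 88.9%, just short. But Monday's first reading and Thursday's second show like product, 63% and 65%, and loading times squared time differs between them by a factor of 0.994, which suits free catalyst growing in from precatalyst in proportion to loading and time. The pooled readings stand at a mean of 1.08 min. If the ratio falls as that catalyst grows, this flask's scaled ratio reaches 0.0526 near 1.21 min and comes to 0.0159 at 4.0 min. That stretches a loose ratio far, so the top is rough. Commit: yes, topping near 96.9%.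

**The forecast.** It says no, with a top of 82%, between 70% and 92%, holding that “consumption of left-handed substrate is slower”. That puts it on the other side of the line from the reckoning above.

**The flask.** It gives yes, with a top of 97.4%.

    reagent + catalyst intermediate B → free catalyst + right-handed product (k = 2.40 × 10⁵ M⁻¹ s⁻¹)
    left-handed substrate ⇌ right-handed substrate (k = 0.0110 s⁻¹)
    precatalyst → free catalyst (k = 0.0200 s⁻¹)
    free catalyst + right-handed substrate ⇌ catalyst intermediate B (K = 860 M⁻¹, k = 1.60 × 10⁶ M⁻¹ s⁻¹)
    free catalyst + left-handed substrate ⇌ catalyst intermediate A (K = 5300 M⁻¹, k = 1.00 × 10⁶ M⁻¹ s⁻¹)
    reagent + catalyst intermediate A → free catalyst + left-handed product (k = 8.90 × 10⁶ M⁻¹ s⁻¹)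
    gas ⇌ reagent, rate k7*(csat - [reagent]) (kL = 7.20 s⁻¹)

**The crossing.** The excess passed 90% at 0.703 min. Read on this flask at 0.400 min, s comes to 13.7. Thursday's s had put the crossing at 39.1%, and right-handed substrate then stood at 37.4% of both charged.

The data were computed with made-up constants.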